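- Amounts come first: if each substrate takes up one coupling partner, as assumed here, the south-west flask holds 0.100 of the substrate charge as coupling partner beyond one equivalent, the excess.

all flasks: substrate 20 mM

| charge | coupling partner | remark | time |
|---|---|---|---|
| south-west | 1.1 equiv | the very flask that is asked about, followed so far |  |
| flask | 1.10 equiv |  | 12 d |

- south-west (time / h: side product / %, target / %): 1.50: 2.6, 25.8; 4.00: 5.3, 28.0; 8.00: 6.9, 28.0; 12.0: 8.0, 28.7; 20.0: 9.1, 28.4; 25.0: 8.6, 28.2

(standard deviation of a reading: 0.3 percentage points)

- a reading or a percentage of target counts all its forms, free or not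

- share of side product in side product plus target at 8.0 min
- share of side product in side product plus target at 6.0 h
- share of side product in side product plus target at 12 d

- In the south-west run, side product forms at a mean rate of 0.0173 h⁻¹ in fractions of the charge up to 1.50 h, but at 0.00275 h⁻¹ between 8.00 h and 12.0 h, a slowing by a factor of 6.29, read from readings with a scatter of 0.3 percentage points.
- Over 1.50 h to 12.0 h, the excess left, reckoned as excess minus side product, falls by a factor of 3.70, which leaves a factor of 1.70 for the scatter and the early span.
- A rate that follows what is left, a pseudo-first-order decay, adds up over time to that amount, so my reckoning takes the excess as the ceiling of side product.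
- The last readings of the south-west run leave 63.2 % of the substrate charge in neither product, more than the excess of 10.0 % of that charge, so if this material is what takes up the coupling partner, the coupling partner is the limiting reagent of this late stage.
- With the target flat, my reckoned share at the end of the flask is 26.2 %.
- The forecast gives 4.5 %, 18 % and 26 %, with ranges 1.5 % to 10 %, 16.5 % to 19.5 % and 23 % to 34 %, saying that the side product “keeps creeping up on a slower clock”.
- The flask gives 1.93 % at 8.0 min, 17.6 % at 6.0 h and 26.1 % at 12 d.

    substrate + target ⇌ idle adduct, settled at all times (K = 27.0 L mol⁻¹)
    coupling partner + intermediate B → side product (k = 0.110 L mol⁻¹ min⁻¹)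
    substrate + coupling partner → target (k = 1.20 L mol⁻¹ min⁻¹)
    coupling partner + intermediate B ⇌ intermediate D (K = 62.0 L mol⁻¹, k = 0.00770 L mol⁻¹ min⁻¹)
    substrate + coupling partner → intermediate A (k = 0.110 L mol⁻¹ min⁻¹)
    intermediate A ⇌ intermediate C (K = 2.00, k = 0.00830 min⁻¹)
    substrate + coupling partner → intermediate B (k = 2.90 L mol⁻¹ min⁻¹)

- In the flask, substrate and coupling partner made target and intermediate B, with half of that turnover done by 0.179 h; the coupling partner left then reacted with intermediate B, with half of that turnover done by 0.170 d, and at 12.0 d side product stood at 10.1 %, beside intermediate B at 58.6 % and coupling partner at 0.00765 % of its own charge. The neighbour flask with 5.0 mM of substrate has the same excess of 0.100; its share was 9.69 % at 6.0 h, and at 12.0 d it held 9.93 % side product, a share of 25.9 %.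

The earlier runs and the new flask are simulated for substances that don't exist.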